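## Retrosynthetic overview

1. The cyclohexene is cut last, as in the plant: an intermolecular [4+2] between a morachalcone A-type 2'-hydroxychalcone (dienophile) and a 6-"dehydrogeranyl" flavanone (diene), made exo- and face-selective by a chiral boron complex bound to the chalcone.
2. The diene comes from a Heck arylation of β-myrcene (which supplies the whole dehydrogeranyl unit in one step) with a 6-iodoflavanone; the iodide comes from 5-OH-directed iodination.
3. The flavanone pyranone ring comes from a chalcone-isomerase-like asymmetric oxa-Michael closure of a 2',6'-dihydroxychalcone (symmetric ring A, so no 6/8 regiochemical issue).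
4. Both chalcones come from Claisen–Schmidt condensations of one shared aldehyde with two acetophenones (a C-prenylated resacetophenone and a mono-protected phloroacetophenone).
5. Ring order: pyranone ring first (step 7), cyclohexene last (step 11); the seven MOM ethers are then removed without protic acid or base (step 12).

Locants: C3'', C4'' and C5'' are the cyclohexene carbons that carry the flavanone, the aroyl group and the 2,4-dioxygenated phenyl group. The target is read as (2S) at the flavanone and (3''R,4''R,5''S) on the cyclohexene, which is the all-trans (exo-type) adduct.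

The pseudo-enantiomeric series of the catalyst in step 7 and the enantiomer of the biaryl diol in step 11 are chosen to give the configurations drawn.

## Route

Step 1
Reactants: 1 (2,4-dihydroxybenzaldehyde)
Product: 2 aldehyde bis-MOM ether [2,4-bis(methoxymethoxy)benzaldehyde]
Conditions: MOMCl (2.6 equiv), K2CO3 (4 equiv), acetone, 0 °C to reflux, 4 h
Reagents that add atoms: chloromethyl methyl ether, COCCl
Why: Williamson-type etherification in which refluxing K2CO3 in acetone alkylates both the free 4-OH and the hydrogen-bonded 2-OH of the aldehyde, with no stereocentre formed.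

Step 2
Reactants: 3 (2,4-dihydroxyacetophenone); 4 (prenyl bromide)
Product: 5 3-prenylresacetophenone [1-[2,4-dihydroxy-3-(3-methylbut-2-enyl)phenyl]ethanone]
Conditions: KOH (10% aq., 2 equiv), 4 (1.0 equiv), 0 °C to rt, 12 h; then dilute HCl
Reagents that add atoms: none
Why: Nuclear prenylation (C-alkylation of an ambident resorcinolate), which in water goes to carbon and mainly to C3 between the two oxygens, so the 3-prenyl isomer is the main C-alkylation product (about 30%, separated by chromatography from the 5-prenyl isomer and the 4-O-prenyl ether), with no stereocentre formed.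

Step 3
Reactants: 5 (3-prenylresacetophenone)
Product: 6 4-O-MOM ketone [1-[2-hydroxy-4-(methoxymethoxy)-3-(3-methylbut-2-enyl)phenyl]ethanone]
Conditions: MOMCl (1.2 equiv), K2CO3 (2 equiv), acetone, rt, 6 h
Reagents that add atoms: chloromethyl methyl ether, COCCl
Why: Chemoselective Williamson etherification of the free and more acidic 4-OH, the 2-OH being locked in a hydrogen bond to the acetyl group and inert at room temperature with one equivalent of reagent.

Step 4
Reactants: 6 (4-O-MOM ketone); 2 (aldehyde bis-MOM ether)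
Product: 7 dienophile chalcone [(E)-1-[2-hydroxy-4-(methoxymethoxy)-3-(3-methylbut-2-enyl)phenyl]-3-[2,4-bis(methoxymethoxy)phenyl]prop-2-en-1-one]
Conditions: KOH (40% aq.), EtOH, 0 °C to rt, 36 h; then cold dilute HCl to pH 6
Reagents that add atoms: none
Why: Claisen–Schmidt condensation in which only the methyl ketone can enolise and E1cB dehydration gives the thermodynamically favoured (E)-enone, MOM ethers and the prenyl group being inert to aqueous hydroxide.

Step 5
Reactants: 8 (2,4,6-trihydroxyacetophenone, used as the monohydrate)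
Product: 9 mono-MOM phloroacetophenone [1-[2,6-dihydroxy-4-(methoxymethoxy)phenyl]ethanone]
Conditions: MOMCl (1.05 equiv), iPr2NEt (1.2 equiv), CH2Cl2–THF, 0 °C, 2 h
Reagents that add atoms: chloromethyl methyl ether, COCCl
Why: Chemoselective mono-etherification, since only the 4-OH (para to the acetyl group) is not hydrogen-bonded to the carbonyl and it is also the most acidic phenol, so one equivalent of reagent gives mainly the 4-O-MOM ether (the bis-ether is removed by chromatography).

Step 6
Reactants: 9 (mono-MOM phloroacetophenone); 2 (aldehyde bis-MOM ether)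
Product: 10 2',6'-dihydroxychalcone [(E)-1-[2,6-dihydroxy-4-(methoxymethoxy)phenyl]-3-[2,4-bis(methoxymethoxy)phenyl]prop-2-en-1-one]
Conditions: KOH (50% aq.), EtOH, rt, 48 h; then AcOH to pH 6 at 0 °C, immediate extraction
Reagents that add atoms: none
Why: Claisen–Schmidt condensation run at high pH, where the product is held as its ring-open phenolate and does not close to the flavanone, followed by cold neutralisation and fast isolation to keep racemic ring closure to a minimum, the (E)-alkene being the thermodynamic product.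

Step 7
Reactants: 10 (2',6'-dihydroxychalcone)
Product: 11 (2S)-flavanone [(2S)-5-hydroxy-7-(methoxymethoxy)-2-[2,4-bis(methoxymethoxy)phenyl]chroman-4-one]
Conditions: 1-[3,5-bis(trifluoromethyl)phenyl]-3-(6'-methoxycinchonan-9-yl)thiourea (10 mol %; 9-epi-quinidine or 9-epi-quinine series, whichever gives the (2S)-flavanone), toluene, −20 to 0 °C, 48–72 h
Reagents that add atoms: none
Why: Proposed new method: a chalcone-isomerase-like 6-endo-trig oxa-Michael addition in which the quinuclidine nitrogen of the bifunctional catalyst deprotonates one of the two equivalent ortho-phenols while the thiourea hydrogen-bonds the enone carbonyl (already polarised and held s-cis by the second, chelated phenol), so that the phenoxide is delivered to one enantiotopic face of the β-carbon and sets C2 as (S), the closest known reactions being cinchona-thiourea-catalysed oxa-Michael closures of 2'-hydroxychalcones activated by an α-ester group and the enzymatic closure of 6'-hydroxychalcones, and the product being guarded against retro-Michael racemisation by its new 5-OH···O=C hydrogen bond and by the absence of a free phenol in ring B.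

Step 8
Reactants: 11 ((2S)-flavanone)
Product: 12 (2S)-6-iodoflavanone [(2S)-5-hydroxy-6-iodo-7-(methoxymethoxy)-2-[2,4-bis(methoxymethoxy)phenyl]chroman-4-one]
Conditions: BnNMe3ICl2 (1.05 equiv), CaCO3 (1.5 equiv), CH2Cl2–MeOH (5:2), rt, 3 h
Reagents that add atoms: benzyltrimethylammonium dichloroiodate, C[N+](C)(C)Cc1ccccc1.Cl[I-]Cl
Why: Electrophilic aromatic iodination of a phenol, in which the dichloroiodate reagent attacks free phenols but not aryl ethers under these buffered conditions (ring B is untouched) and 5-hydroxy-7-alkoxyflavanones react ortho to the chelated 5-OH at C6 in preference to C8, the C2 stereocentre not being involved.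

Step 9
Reactants: 12 ((2S)-6-iodoflavanone)
Product: 13 (2S)-6-iodoflavanone tetra-MOM ether [(2S)-6-iodo-5,7-bis(methoxymethoxy)-2-[2,4-bis(methoxymethoxy)phenyl]chroman-4-one]
Conditions: MOMCl (5 equiv), iPr2NEt (6 equiv), CH2Cl2, 40 °C, 24 h
Reagents that add atoms: chloromethyl methyl ether, COCCl
Why: O-alkylation of the hindered chelated 5-OH with excess reagent and a non-nucleophilic amine base, needed because an ortho-hydroxy aryl iodide would undergo Larock-type heteroannulation with a 1,3-diene in the next step, and done without carbonate or hydride bases because these could open the flavanone by retro-oxa-Michael reaction and racemise C2.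

Step 10
Reactants: 13 ((2S)-6-iodoflavanone tetra-MOM ether); 14 (β-myrcene)
Product: 15 (2S)-dienyl flavanone [(2S)-5,7-bis(methoxymethoxy)-2-[2,4-bis(methoxymethoxy)phenyl]-6-[(1E)-7-methyl-3-methylideneocta-1,6-dienyl]chroman-4-one]
Conditions: 14 (5 equiv), Pd(OAc)2 (10 mol %), Ag2CO3 (1.2 equiv), DMF, 60 °C, 12 h, dark
Reagents that add atoms: none
Why: Mizoroki–Heck arylation of a 1,3-diene, in which the aryl–palladium species adds to the unsubstituted vinyl terminus of myrcene (the least hindered alkene carbon, as in Heck arylations of isoprene) and β-hydride elimination of the benzylic hydrogen gives the conjugated (E)-1-aryl diene, while Ag2CO3 removes iodide and is too weak a base to open the flavanone.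

Step 11
Reactants: 7 (dienophile chalcone); 15 ((2S)-dienyl flavanone)
Product: 18 hepta-MOM exo cycloadduct [(2S; 3''R,4''R,5''S), 2'-OH of the aroyl ring free], via chalcone boron chelate 16 (not isolated), via boron-bound cycloadduct 17 (not isolated)
Conditions: BH3·THF (1.2 equiv), AcOH (1.2 equiv), 3,3'-diphenyl-[2,2'-binaphthalene]-1,1'-diol (1.2 equiv) of the handedness that delivers the (3''R,4''R,5''S) adduct, THF, rt, 1 h, evaporate; then 7 (1.0 equiv), 15 (1.3 equiv), 4 Å molecular sieves, PhCF3, rt, 48 h; H2O work-up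
Reagents that add atoms: none
Why: Biomimetic intermolecular Diels–Alder reaction promoted by a chiral boron Lewis acid, in which the 2'-hydroxychalcone binds boron as a phenoxide/carbonyl chelate (16) that lowers its LUMO, the nucleophilic CH2 terminus of the diene bonds to the β-carbon and the aryl-bearing terminus to the α-carbon (the required regiochemistry), the (E)-enone geometry fixes the groups at C4'' and C5'' trans, the exo transition state (aroyl group turned away from the diene, hence trans to the flavanone at C3'') is favoured because the di-ortho-substituted aryl group of the diene clashes with the ligand-bearing borate in the endo mode, and the biaryl ligand shields one face of the bound enone so that C3'', C4'' and C5'' are set as R, R and S under reagent control, the remote C2 centre of the diene having no say.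

Step 12
Reactants: 18 (hepta-MOM exo cycloadduct)
Product: 20 CNP0256494.1, via heptakis(trimethylsilyl) ether 19 (not isolated)
Conditions: TMSOTf (16 equiv), 2,2'-bipyridyl (24 equiv), CH3CN–CH2Cl2, 0 °C to rt, 3 h; then H2O, rt, 1 h
Reagents that add atoms: none
Why: Acetal exchange with a silyl triflate buffered by 2,2'-bipyridyl, which converts each aromatic MOM ether into a trimethylsilyl ether (19; the chelated phenol may be silylated as well) without protic acid before water cleaves all Si–O bonds at neutral pH, so that acid-catalysed ketalisation of the aryl ketone by the neighbouring phenols, cyclisation of the prenyl groups and base-induced ring opening of the 2',4'-dihydroxyflavanone are all avoided, no stereocentre being touched (C4'' already sits in the thermodynamically preferred all-trans arrangement).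

## Compound list

1 | 2,4-dihydroxybenzaldehyde | O=Cc1ccc(O)cc1O | starting material
2 | 2,4-bis(methoxymethoxy)benzaldehyde | COCOc1ccc(C=O)c(OCOC)c1 | intermediate
3 | 1-(2,4-dihydroxyphenyl)ethanone (2,4-dihydroxyacetophenone) | CC(=O)c1ccc(O)cc1O | starting material
4 | 1-bromo-3-methylbut-2-ene (prenyl bromide) | CC(C)=CCBr | starting material
5 | 1-[2,4-dihydroxy-3-(3-methylbut-2-enyl)phenyl]ethanone | CC(=O)c1ccc(O)c(CC=C(C)C)c1O | intermediate
6 | 1-[2-hydroxy-4-(methoxymethoxy)-3-(3-methylbut-2-enyl)phenyl]ethanone | CC(=O)c1ccc(OCOC)c(CC=C(C)C)c1O | intermediate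
7 | (E)-1-[2-hydroxy-4-(methoxymethoxy)-3-(3-methylbut-2-enyl)phenyl]-3-[2,4-bis(methoxymethoxy)phenyl]prop-2-en-1-one (tri-MOM morachalcone A) | CC(C)=CCc1c(OCOC)ccc(C(=O)/C=C/c2ccc(OCOC)cc2OCOC)c1O | intermediate
8 | 1-(2,4,6-trihydroxyphenyl)ethanone (2,4,6-trihydroxyacetophenone) | CC(=O)c1c(O)cc(O)cc1O | starting material
9 | 1-[2,6-dihydroxy-4-(methoxymethoxy)phenyl]ethanone | CC(=O)c1c(O)cc(OCOC)cc1O | intermediate
10 | (E)-1-[2,6-dihydroxy-4-(methoxymethoxy)phenyl]-3-[2,4-bis(methoxymethoxy)phenyl]prop-2-en-1-one | COCOc1cc(O)c(C(=O)/C=C/c2ccc(OCOC)cc2OCOC)c(O)c1 | intermediate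
11 | (2S)-5-hydroxy-7-(methoxymethoxy)-2-[2,4-bis(methoxymethoxy)phenyl]chroman-4-one | COCOc1cc(O)c2C(=O)C[C@@H](c3ccc(OCOC)cc3OCOC)Oc2c1 | intermediate
12 | (2S)-5-hydroxy-6-iodo-7-(methoxymethoxy)-2-[2,4-bis(methoxymethoxy)phenyl]chroman-4-one | COCOc1cc2c(c(O)c1I)C(=O)C[C@@H](c1ccc(OCOC)cc1OCOC)O2 | intermediate
13 | (2S)-6-iodo-5,7-bis(methoxymethoxy)-2-[2,4-bis(methoxymethoxy)phenyl]chroman-4-one | COCOc1cc2c(c(OCOC)c1I)C(=O)C[C@@H](c1ccc(OCOC)cc1OCOC)O2 | intermediate
14 | β-myrcene (7-methyl-3-methylideneocta-1,6-diene) | C=CC(=C)CCC=C(C)C | starting material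
15 | (2S)-5,7-bis(methoxymethoxy)-2-[2,4-bis(methoxymethoxy)phenyl]-6-[(1E)-7-methyl-3-methylideneocta-1,6-dienyl]chroman-4-one | CC(C)=CCCC(=C)/C=C/c1c(OCOC)cc2c(c1OCOC)C(=O)C[C@@H](c1ccc(OCOC)cc1OCOC)O2 | intermediate
16 | chalcone boron chelate: spiro-borate in which boron carries the 3,3'-diphenyl-[2,2'-binaphthalene]-1,1'-diolate and the 2'-phenoxide and carbonyl oxygen of 7 (hand of the axis not drawn here or in 17) | CC(C)=CCc1c(OCOC)ccc2c1O[B-]3(Oc4c(c(-c5ccccc5)cc5ccccc45)-c4c(O3)c5ccccc5cc4-c4ccccc4)[O+]=C2/C=C/c1ccc(OCOC)cc1OCOC | intermediate (not isolated)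
17 | boron-bound cycloadduct: the same spiro-borate carried by the phenoxide and ketone oxygen of 18, (2S; 3''R,4''R,5''S) | CC(C)=CCCC1=C[C@@H](c2c(OCOC)cc3c(c2OCOC)C(=O)C[C@@H](c2ccc(OCOC)cc2OCOC)O3)[C@H](C2=[O+][B-]6(Oc7c(c(-c8ccccc8)cc8ccccc78)-c7c(O6)c8ccccc8cc7-c7ccccc7)Oc6c(CC=C(C)C)c(OCOC)ccc62)[C@@H](c2ccc(OCOC)cc2OCOC)C1 | intermediate (not isolated)
18 | {(1R,2R,6S)-2-[(2S)-5,7-bis(methoxymethoxy)-2-[2,4-bis(methoxymethoxy)phenyl]-4-oxochroman-6-yl]-6-[2,4-bis(methoxymethoxy)phenyl]-4-(4-methylpent-3-enyl)cyclohex-3-en-1-yl}[2-hydroxy-4-(methoxymethoxy)-3-(3-methylbut-2-enyl)phenyl]methanone; all-trans, that is (3''R,4''R,5''S) | CC(C)=CCCC1=C[C@@H](c2c(OCOC)cc3c(c2OCOC)C(=O)C[C@@H](c2ccc(OCOC)cc2OCOC)O3)[C@H](C(=O)c2ccc(OCOC)c(CC=C(C)C)c2O)[C@@H](c2ccc(OCOC)cc2OCOC)C1 | intermediate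
19 | heptakis(trimethylsilyl) ether of 20 (all seven former MOM positions as OSiMe3, chelated 2'-OH shown free), (2S; 3''R,4''R,5''S) | CC(C)=CCCC1=C[C@@H](c2c(O[Si](C)(C)C)cc3c(c2O[Si](C)(C)C)C(=O)C[C@@H](c2ccc(O[Si](C)(C)C)cc2O[Si](C)(C)C)O3)[C@H](C(=O)c2ccc(O[Si](C)(C)C)c(CC=C(C)C)c2O)[C@@H](c2ccc(O[Si](C)(C)C)cc2O[Si](C)(C)C)C1 | intermediate (not isolated)
20 | CNP0256494.1: {(1R,2R,6S)-2-[(2S)-2-(2,4-dihydroxyphenyl)-5,7-dihydroxy-4-oxochroman-6-yl]-6-(2,4-dihydroxyphenyl)-4-(4-methylpent-3-enyl)cyclohex-3-en-1-yl}[2,4-dihydroxy-3-(3-methylbut-2-enyl)phenyl]methanone | CC(C)=CCCC1=C[C@@H](c2c(O)cc3c(c2O)C(=O)C[C@@H](c2ccc(O)cc2O)O3)[C@H](C(=O)c2ccc(O)c(CC=C(C)C)c2O)[C@@H](c2ccc(O)cc2O)C1 | target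

## Step count and risks

Total step count: 12. Longest linear sequence: 8 steps (steps 5, 6, 7, 8, 9, 10, 11, 12 from 8; equally steps 1, 6, 7, 8, 9, 10, 11, 12 from 1).

The three steps most likely to fail:

**Step 7 (asymmetric oxa-Michael closure).** High enantioselectivity has not been shown for an unactivated 2',6'-dihydroxychalcone. The reaction is reversible in principle and an uncatalysed racemic closure competes. The fallback sets out from 10 and comes back at 11. Chalcone 10 is closed without induction (NaOAc, EtOH, reflux) to the racemic flavanone F1. F1 is then resolved kinetically by Noyori-type asymmetric transfer hydrogenation ([RhCl(C5Me5)((1R,2R)-TsNCHPhCHPhNH2)] 1 mol %, HCO2H–Et3N 5:2, EtOAc, 40 °C, stopped near 50% conversion). The (2R) enantiomer is reduced to the cis-flavan-4-ol F2, and unreduced (2S)-11 is recovered by chromatography (at most 50%). Stereocontrol thus moves from the ring closure to a later resolution.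

**Step 11 (chiral boron Diels–Alder reaction).** The exo/endo ratio with this diene is not known, and the fixed (2S) centre could make the pairing with the ligand mismatched. The fallback sets out from 7 and 15 and comes back at 18. Reagent control is given up: the cycloaddition is run with an achiral electron-transfer catalyst, silica-supported silver nanoparticles (zerovalent silver, Ag on SiO2, about 0.3 mol % Ag, CH2Cl2, 50 °C, 24–48 h). Because 15 is already enantiopure, the four cycloadducts are diastereomers and are separated by preparative HPLC. They are 18, its exo diastereomer F3 (3''S,4''S,5''R) and the two endo diastereomers F4 (3''S,4''R,5''S) and F5 (3''R,4''S,5''R).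

**Step 12 (sevenfold MOM removal).** The exo adduct can ketalise at its aryl ketone under Lewis or protic acid, the prenyl groups can cyclise onto their ortho-phenols, and the flavanone racemises under base. The fallback changes the protecting groups before the cycloaddition; it sets out from 7 and 12 and comes back at 20.
- Chalcone 7 is freed with HCl (3 M aq.) in MeOH at 40 °C to morachalcone A F6, which is acetylated (Ac2O 3.3 equiv, pyridine, 0 °C) to the 4',2,4-triacetate F7 with the chelated 2'-OH left free.
- Iodoflavanone 12 is freed in the same way to (2S)-6-iodo-5,7,2',4'-tetrahydroxyflavanone F8 and peracetylated (Ac2O, pyridine, DMAP, rt) to the tetraacetate F9.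
- Heck arylation of 14 with F9 under the conditions of step 10 gives the diene tetraacetate F10.
- The boron-promoted cycloaddition of F7 with F10 under the conditions of step 11 gives the heptaacetate cycloadduct F11.
- F11 is deacetylated under neutral conditions (NH4OAc, MeOH–H2O, rt) to 20, so that no acid is used after the cycloaddition.

## Further compounds

F1 | step 7 | racemic 5-hydroxy-7-(methoxymethoxy)-2-[2,4-bis(methoxymethoxy)phenyl]chroman-4-one | COCOc1cc(O)c2C(=O)CC(c3ccc(OCOC)cc3OCOC)Oc2c1
F2 | step 7 | (2R,4R)-7-(methoxymethoxy)-2-[2,4-bis(methoxymethoxy)phenyl]chromane-4,5-diol (cis-flavan-4-ol) | COCOc1cc(O)c2[C@H](O)C[C@H](c3ccc(OCOC)cc3OCOC)Oc2c1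
F3 | step 11 | exo diastereomer of 18, (2S; 3''S,4''S,5''R) | CC(C)=CCCC1=C[C@H](c2c(OCOC)cc3c(c2OCOC)C(=O)C[C@@H](c2ccc(OCOC)cc2OCOC)O3)[C@@H](C(=O)c2ccc(OCOC)c(CC=C(C)C)c2O)[C@H](c2ccc(OCOC)cc2OCOC)C1
F4 | step 11 | endo diastereomer of 18, (2S; 3''S,4''R,5''S) | CC(C)=CCCC1=C[C@H](c2c(OCOC)cc3c(c2OCOC)C(=O)C[C@@H](c2ccc(OCOC)cc2OCOC)O3)[C@H](C(=O)c2ccc(OCOC)c(CC=C(C)C)c2O)[C@@H](c2ccc(OCOC)cc2OCOC)C1
F5 | step 11 | endo diastereomer of 18, (2S; 3''R,4''S,5''R) | CC(C)=CCCC1=C[C@@H](c2c(OCOC)cc3c(c2OCOC)C(=O)C[C@@H](c2ccc(OCOC)cc2OCOC)O3)[C@@H](C(=O)c2ccc(OCOC)c(CC=C(C)C)c2O)[C@H](c2ccc(OCOC)cc2OCOC)C1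
F6 | step 12 | morachalcone A, (E)-1-[2,4-dihydroxy-3-(3-methylbut-2-enyl)phenyl]-3-(2,4-dihydroxyphenyl)prop-2-en-1-one | CC(C)=CCc1c(O)ccc(C(=O)/C=C/c2ccc(O)cc2O)c1O
F7 | step 12 | morachalcone A 4',2,4-triacetate (2'-OH free) | CC(C)=CCc1c(OC(C)=O)ccc(C(=O)/C=C/c2ccc(OC(C)=O)cc2OC(C)=O)c1O
F8 | step 12 | (2S)-2-(2,4-dihydroxyphenyl)-5,7-dihydroxy-6-iodochroman-4-one | Oc1cc2c(c(O)c1I)C(=O)C[C@@H](c1ccc(O)cc1O)O2
F9 | step 12 | (2S)-5,7-diacetoxy-2-(2,4-diacetoxyphenyl)-6-iodochroman-4-one | CC(=O)Oc1cc2c(c(OC(C)=O)c1I)C(=O)C[C@@H](c1ccc(OC(C)=O)cc1OC(C)=O)O2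
F10 | step 12 | (2S)-5,7-diacetoxy-2-(2,4-diacetoxyphenyl)-6-[(1E)-7-methyl-3-methylideneocta-1,6-dienyl]chroman-4-one | CC(C)=CCCC(=C)/C=C/c1c(OC(C)=O)cc2c(c1OC(C)=O)C(=O)C[C@@H](c1ccc(OC(C)=O)cc1OC(C)=O)O2
F11 | step 12 | heptaacetate of 20 (2'-OH of the aroyl ring free), (2S; 3''R,4''R,5''S) | CC(C)=CCCC1=C[C@@H](c2c(OC(C)=O)cc3c(c2OC(C)=O)C(=O)C[C@@H](c2ccc(OC(C)=O)cc2OC(C)=O)O3)[C@H](C(=O)c2ccc(OC(C)=O)c(CC=C(C)C)c2O)[C@@H](c2ccc(OC(C)=O)cc2OC(C)=O)C1
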